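**Strategy**

Each arm is numbered from the ester carbonyl C1 to the methyl C6; ring A is the quinone, B and C the phenol rings, D and E the oxiranes. Everything rests on cutting both C3–C4 bonds between the enoate carbons and oxirane carbon C4. The key step exploits the trans C4–C5 oxiranes of rings D and E, which are the closure products of anti C4-hydroxy/C5-chloro pairs: the bis(zinc acetylide) of a hydroquinone bis-propiolate (ring A carbonyl oxygens as PMB ethers, ring B and C phenols as TBS ethers) adds to two molecules of (R)-2-chloropropanal, forming both C3–C4 bonds and, under control of the bought C5 centre, both C4 stereocentres at once.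

Key step: step 6

Assumption: (S,S)-ProPhenol is taken as the ligand enantiomer that steers the acetylide to the Si face of an aliphatic aldehyde, the face already preferred by Cornforth control in (R)-2-chloropropanal; should a test reaction show the opposite sense, (R,R)-ProPhenol is used with no other change.

Remark: the core is entered from bromanil, because alkoxide substitution on a tetrahaloquinone fixes the 2,5-dialkoxy pattern unambiguously and avoids O-alkylation of an acidic dihydroxyquinone.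

Remark: steps 1, 2, 4 and 6 are twofold reactions on a symmetric core, so two molecules of the partner are built into each product.

**Route**

Step 1
Reactants: 1 tetrabromo-1,4-benzoquinone (bromanil)
Product: 2 2,5-dibromo-3,6-bis[(4-methoxybenzyl)oxy]-1,4-benzoquinone
Conditions: 4-methoxybenzyl alcohol (2.05 equiv), NaH (2.0 equiv), THF, 0 °C; alkoxide added slowly to 1, THF, −40 °C to 0 °C
Reagents that add atoms: 4-methoxybenzyl alcohol, COc1ccc(CO)cc1
Why: Twofold vinylic addition–elimination of an alkoxide on a tetrahalo-p-benzoquinone (as in the methoxide/chloranil reaction) should take up two molecules of the alkoxide and stop at the para 2,5-dialkoxy-3,6-dibromo stage, because the first alkoxy group deactivates its own vinylogous ester half and directs the second attack to the opposite C–Br.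

Step 2
Reactants: 2 2,5-dibromo-3,6-bis[(4-methoxybenzyl)oxy]-1,4-benzoquinone; 3 [4-(tert-butyldimethylsilyloxy)phenyl]boronic acid
Product: 4 2,5-bis[4-(tert-butyldimethylsilyloxy)phenyl]-3,6-bis[(4-methoxybenzyl)oxy]-1,4-benzoquinone
Conditions: 3 (2.6 equiv in all), PdCl2(dppf) (10 mol %), K3PO4 (4 equiv), 1,4-dioxane, 80 °C, Ar
Reagents that add atoms: [4-(tert-butyldimethylsilyloxy)phenyl]boronic acid 3 (second equivalent), CC(C)(C)[Si](C)(C)Oc1ccc(B(O)O)cc1
Why: Double Suzuki–Miyaura coupling at the two vinylic C–Br bonds of a 2,5-dibromo-3,6-dialkoxybenzoquinone, one molecule of 3 per bromide, is a known entry to terphenylquinones, and the mild phosphate base should spare the aryl silyl ethers and the vinylogous PMB esters.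

Step 3
Reactants: 4 2,5-bis[4-(tert-butyldimethylsilyloxy)phenyl]-3,6-bis[(4-methoxybenzyl)oxy]-1,4-benzoquinone
Product: 5 2,5-bis[4-(tert-butyldimethylsilyloxy)phenyl]-3,6-bis[(4-methoxybenzyl)oxy]benzene-1,4-diol
Conditions: Na2S2O4, THF/H2O, rt, Ar; crude diol used at once
Reagents that add atoms: none
Why: Dithionite reduction of a p-benzoquinone to its hydroquinone turns the vinylogous PMB esters into ordinary aryl PMB ethers and frees exactly the two oxygens that are to carry the arms.

Step 4
Reactants: 5 2,5-bis[4-(tert-butyldimethylsilyloxy)phenyl]-3,6-bis[(4-methoxybenzyl)oxy]benzene-1,4-diol; 6 propiolic acid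
Product: 7 2,5-bis[4-(tert-butyldimethylsilyloxy)phenyl]-3,6-bis[(4-methoxybenzyl)oxy]-1,4-phenylene bis(prop-2-ynoate)
Conditions: 6 (3 equiv in all), DIC (3 equiv), DMAP (5 mol %), CH2Cl2, −20 °C to 0 °C, Ar
Reagents that add atoms: propiolic acid 6 (second equivalent), C#CC(=O)O
Why: Steglich-type carbodiimide esterification, one molecule of 6 per phenol, is the standard route to aryl propiolates, and the small linear acyl group should reach the flanked phenols while low temperature and little DMAP suppress conjugate addition to the ynoate.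

Step 5
Reactants: 8 methyl (R)-2-chloropropanoate
Product: 10 (R)-2-chloropropanal, via aluminium hemiacetal 9 (not isolated)
Conditions: i-Bu2AlH (1.05 equiv), toluene, −78 °C; Na2SO4·10H2O quench at −78 °C, cold filtration, 4 Å MS; cold toluene solution used at once
Reagents that add atoms: none
Why: Half-reduction of an ester with i-Bu2AlH stops at the aldehyde because tetrahedral hemiacetal 9 persists at −78 °C until work-up, and the cold, base-free handling should leave the C2 stereocentre untouched.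

Step 6
Reactants: 7 2,5-bis[4-(tert-butyldimethylsilyloxy)phenyl]-3,6-bis[(4-methoxybenzyl)oxy]-1,4-phenylene bis(prop-2-ynoate); 10 (R)-2-chloropropanal
Product: 13 bis[(4S,5R)-5-chloro-4-hydroxyhex-2-ynoate] of the protected hydroquinone (bis-chlorohydrin), via bis(methylzinc acetylide) 11 (not isolated), via bis(methylzinc alkoxide) 12 (not isolated)
Conditions: Me2Zn (3 equiv per alkyne), (S,S)-ProPhenol (20 mol % per alkyne), Ph3P=O (40 mol % per alkyne), toluene, 4 °C, 1.5 h; then 10 (2.5 equiv per alkyne, cold toluene solution), 4 °C; aq. NH4Cl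
Reagents that add atoms: (R)-2-chloropropanal 10 (second molecule), C[C@@H](Cl)C=O
Why: Me2Zn and the ProPhenol ligand assemble a dinuclear zinc complex that deprotonates each propiolate C–H (methane is lost) to give alkynylzinc 11, while the second zinc binds one molecule of aldehyde per arm and the acetylide carbon C3 is delivered to carbonyl carbon C4 to give zinc alkoxide 12, protonated on work-up. The closest known reactions are the zinc–ProPhenol addition of alkyl propiolates to aldehydes and the anti-selective addition of metal acetylides to α-chloro aldehydes. No ring is closed. Each new stereocentre (C4 and C4′) is controlled by the purchased chlorine-bearing C5 centre: in the Cornforth arrangement C–Cl lies anti to C=O and the nucleophile passes hydrogen and not methyl, so it attacks the Si face and should give 4S next to 5R (1,2-anti), with the ligand enantiomer chosen to favour the same face. The step needs 1,2-anti selectivity on both arms and carbonyl addition that leaves the aryl esters alone; the first is secured by the α-chlorine (with 10 freshly made and kept cold so that it keeps its configuration), the second by the weakly basic zinc reagents, the doubly ortho-substituted aryl esters and the linear ynoate, which holds each C4 alkoxide out of reach of its own ester.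

Step 7
Reactants: 13 bis[(4S,5R)-5-chloro-4-hydroxyhex-2-ynoate] of the protected hydroquinone
Product: 14 2,5-bis[4-(tert-butyldimethylsilyloxy)phenyl]-3,6-bis[(4-methoxybenzyl)oxy]-1,4-phenylene bis[(4S,5S)-4,5-epoxyhex-2-ynoate]
Conditions: Ag2O (4 equiv), AgOSO2CF3 (20 mol %), 4 Å MS, THF, dark, rt
Reagents that add atoms: none
Why: Silver-assisted intramolecular Williamson etherification, in which Ag+ abstracts chloride while the C4 hydroxyl attacks C5 from the rear (3-exo-tet, inversion at C5, C4 unchanged), should turn each anti-chlorohydrin into the trans (4S,5S) oxirane, and the base-free medium spares the aryl ynoate esters and avoids base-triggered isomerisation of the γ-hydroxy ynoate.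

Step 8
Reactants: 14 bis[(4S,5S)-4,5-epoxyhex-2-ynoate] of the protected hydroquinone
Product: 15 2,5-bis[4-(tert-butyldimethylsilyloxy)phenyl]-3,6-bis[(4-methoxybenzyl)oxy]-1,4-phenylene bis[(2Z,4S,5S)-4,5-epoxyhex-2-enoate]
Conditions: H2 (1 atm), Pd/CaCO3 poisoned with Pb(OAc)2 (Lindlar catalyst), quinoline, EtOAc, 0 °C to rt, stopped after uptake of 2 equiv
Reagents that add atoms: none
Why: Lindlar semi-hydrogenation delivers H2 syn to each alkyne on the poisoned palladium surface and should give the Z enoates with oxiranes, benzylic ethers and silyl ethers intact; lactonisation is impossible because the C4 oxygen is already tied up in the oxirane.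

Step 9
Reactants: 15 bis[(2Z,4S,5S)-4,5-epoxyhex-2-enoate] of the protected hydroquinone
Product: 16 2,5-bis(4-hydroxyphenyl)-3,6-bis[(4-methoxybenzyl)oxy]-1,4-phenylene bis[(2Z,4S,5S)-4,5-epoxyhex-2-enoate]
Conditions: Et3N·3HF, MeCN/THF, rt
Reagents that add atoms: none
Why: Fluoride-induced Si–O cleavage of aryl silyl ethers proceeds under the weakly acidic, non-nucleophilic conditions of an amine–HF reagent, which should leave the aryl esters (no phenoxide, hence no acyl transfer), the oxiranes and the PMB ethers alone.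

Step 10
Reactants: 16 2,5-bis(4-hydroxyphenyl)-3,6-bis[(4-methoxybenzyl)oxy]-1,4-phenylene bis[(2Z,4S,5S)-4,5-epoxyhex-2-enoate]
Product: 18 2,5-bis(4-hydroxyphenyl)-3,6-dioxocyclohexa-1,4-diene-1,4-diyl bis[(2Z,4S,5S)-4,5-epoxyhex-2-enoate] (target), via free hydroquinone diester 17 (not isolated)
Conditions: DDQ (3.3 equiv), CH2Cl2/pH 7 phosphate buffer, 0 °C to rt; neutral work-up
Reagents that add atoms: none
Why: Oxidative PMB ether cleavage by DDQ (benzylic hydride abstraction, then hydrolysis of the oxocarbenium ion) should free hydroquinone 17, which further DDQ dehydrogenates at once to the p-quinone (standard hydroquinone oxidation), so that the leuco compound has no time for 1,2-acyl shifts and the buffer shields the vinyl oxiranes from acidic DDQH2.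

**Compound list**

1 | tetrabromo-1,4-benzoquinone (bromanil) | O=C1C(Br)=C(Br)C(=O)C(Br)=C1Br | starting material
2 | 2,5-dibromo-3,6-bis[(4-methoxybenzyl)oxy]-1,4-benzoquinone | O=C1C(Br)=C(OCc2ccc(OC)cc2)C(=O)C(Br)=C1OCc1ccc(OC)cc1 | intermediate
3 | [4-(tert-butyldimethylsilyloxy)phenyl]boronic acid | CC(C)(C)[Si](C)(C)Oc1ccc(B(O)O)cc1 | starting material
4 | 2,5-bis[4-(tert-butyldimethylsilyloxy)phenyl]-3,6-bis[(4-methoxybenzyl)oxy]-1,4-benzoquinone | O=C1C(c2ccc(O[Si](C)(C)C(C)(C)C)cc2)=C(OCc2ccc(OC)cc2)C(=O)C(c2ccc(O[Si](C)(C)C(C)(C)C)cc2)=C1OCc1ccc(OC)cc1 | intermediate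
5 | 2,5-bis[4-(tert-butyldimethylsilyloxy)phenyl]-3,6-bis[(4-methoxybenzyl)oxy]benzene-1,4-diol | Oc1c(-c2ccc(O[Si](C)(C)C(C)(C)C)cc2)c(OCc2ccc(OC)cc2)c(O)c(-c2ccc(O[Si](C)(C)C(C)(C)C)cc2)c1OCc1ccc(OC)cc1 | intermediate
6 | propiolic acid | C#CC(=O)O | starting material
7 | 2,5-bis[4-(tert-butyldimethylsilyloxy)phenyl]-3,6-bis[(4-methoxybenzyl)oxy]-1,4-phenylene bis(prop-2-ynoate) | C#CC(=O)Oc1c(-c2ccc(O[Si](C)(C)C(C)(C)C)cc2)c(OCc2ccc(OC)cc2)c(OC(=O)C#C)c(-c2ccc(O[Si](C)(C)C(C)(C)C)cc2)c1OCc1ccc(OC)cc1 | intermediate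
8 | methyl (R)-2-chloropropanoate | C[C@@H](Cl)C(=O)OC | starting material
9 | diisobutylaluminium (2R)-2-chloro-1-methoxypropan-1-olate (tetrahedral hemiacetal, C1 undefined) | C[C@@H](Cl)C(OC)O[Al](CC(C)C)CC(C)C | intermediate
10 | (R)-2-chloropropanal | C[C@@H](Cl)C=O | intermediate
11 | bis(methylzinc acetylide) of 7 | C[Zn]C#CC(=O)Oc1c(-c2ccc(O[Si](C)(C)C(C)(C)C)cc2)c(OCc2ccc(OC)cc2)c(OC(=O)C#C[Zn]C)c(-c2ccc(O[Si](C)(C)C(C)(C)C)cc2)c1OCc1ccc(OC)cc1 | intermediate
12 | bis(methylzinc alkoxide) of 13 | C[C@@H](Cl)[C@@H](O[Zn]C)C#CC(=O)Oc1c(-c2ccc(O[Si](C)(C)C(C)(C)C)cc2)c(OCc2ccc(OC)cc2)c(OC(=O)C#C[C@H](O[Zn]C)[C@@H](C)Cl)c(-c2ccc(O[Si](C)(C)C(C)(C)C)cc2)c1OCc1ccc(OC)cc1 | intermediate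
13 | 2,5-bis[4-(tert-butyldimethylsilyloxy)phenyl]-3,6-bis[(4-methoxybenzyl)oxy]-1,4-phenylene bis[(4S,5R)-5-chloro-4-hydroxyhex-2-ynoate] | C[C@@H](Cl)[C@@H](O)C#CC(=O)Oc1c(-c2ccc(O[Si](C)(C)C(C)(C)C)cc2)c(OCc2ccc(OC)cc2)c(OC(=O)C#C[C@H](O)[C@@H](C)Cl)c(-c2ccc(O[Si](C)(C)C(C)(C)C)cc2)c1OCc1ccc(OC)cc1 | intermediate
14 | 2,5-bis[4-(tert-butyldimethylsilyloxy)phenyl]-3,6-bis[(4-methoxybenzyl)oxy]-1,4-phenylene bis[(4S,5S)-4,5-epoxyhex-2-ynoate] | C[C@@H]1O[C@H]1C#CC(=O)Oc1c(-c2ccc(O[Si](C)(C)C(C)(C)C)cc2)c(OCc2ccc(OC)cc2)c(OC(=O)C#C[C@@H]2O[C@H]2C)c(-c2ccc(O[Si](C)(C)C(C)(C)C)cc2)c1OCc1ccc(OC)cc1 | intermediate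
15 | 2,5-bis[4-(tert-butyldimethylsilyloxy)phenyl]-3,6-bis[(4-methoxybenzyl)oxy]-1,4-phenylene bis[(2Z,4S,5S)-4,5-epoxyhex-2-enoate] | C[C@@H]1O[C@H]1/C=C\C(=O)Oc1c(-c2ccc(O[Si](C)(C)C(C)(C)C)cc2)c(OCc2ccc(OC)cc2)c(OC(=O)/C=C\[C@@H]2O[C@H]2C)c(-c2ccc(O[Si](C)(C)C(C)(C)C)cc2)c1OCc1ccc(OC)cc1 | intermediate
16 | 2,5-bis(4-hydroxyphenyl)-3,6-bis[(4-methoxybenzyl)oxy]-1,4-phenylene bis[(2Z,4S,5S)-4,5-epoxyhex-2-enoate] | C[C@@H]1O[C@H]1/C=C\C(=O)Oc1c(-c2ccc(O)cc2)c(OCc2ccc(OC)cc2)c(OC(=O)/C=C\[C@@H]2O[C@H]2C)c(-c2ccc(O)cc2)c1OCc1ccc(OC)cc1 | intermediate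
17 | 3,6-dihydroxy-2,5-bis(4-hydroxyphenyl)-1,4-phenylene bis[(2Z,4S,5S)-4,5-epoxyhex-2-enoate] | C[C@@H]1O[C@H]1/C=C\C(=O)Oc1c(-c2ccc(O)cc2)c(O)c(OC(=O)/C=C\[C@@H]2O[C@H]2C)c(-c2ccc(O)cc2)c1O | intermediate
18 | 2,5-bis(4-hydroxyphenyl)-3,6-dioxocyclohexa-1,4-diene-1,4-diyl bis[(2Z,4S,5S)-4,5-epoxyhex-2-enoate] (CNP0407724.1) | C[C@@H]1O[C@H]1/C=C\C(=O)OC1=C(c2ccc(O)cc2)C(=O)C(OC(=O)/C=C\[C@@H]2O[C@H]2C)=C(c2ccc(O)cc2)C1=O | target

**Step count and risks**

Total step count: 10. Longest linear sequence: 9 steps (steps 1, 2, 3, 4, 6, 7, 8, 9, 10); step 5 is a one-step side branch.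

Steps most likely to fail:

Step 6. The second addition may stall, 10 may lose its configuration at the zinc alkoxide stage and erode the anti selectivity, or methyl transfer from zinc may compete. The fallback sets out from diol 5 and comes back at 15, building the arms by Z-selective olefination with the oxirane already in place. Diol 5 is esterified (DIC, catalytic DMAP, CH2Cl2) with two equivalents of (diphenoxyphosphoryl)acetic acid to give 2,5-bis[4-(tert-butyldimethylsilyloxy)phenyl]-3,6-bis[(4-methoxybenzyl)oxy]-1,4-phenylene bis[(diphenoxyphosphoryl)acetate] F1. Sharpless epoxidation of (E)-but-2-en-1-ol (Ti(OiPr)4, L-(+)-diethyl tartrate, t-BuOOH, 4 Å MS, −20 °C) gives [(2S,3S)-3-methyloxiran-2-yl]methanol F2, which Dess–Martin periodinane (NaHCO3, CH2Cl2) oxidises to (2R,3S)-3-methyloxirane-2-carbaldehyde F3; the C2 descriptor changes by priority only. An Ando-type Horner–Wadsworth–Emmons reaction of F1 (NaH, THF, −78 °C) with two equivalents of F3 should then give the Z,Z bis-enoate 15 and makes steps 6 to 8 unnecessary.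

Step 7. Chloride departure may be sluggish, the γ-hydroxy ynoate may isomerise to a γ-oxo enoate, or the aryl esters may be cleaved if stronger bases are needed. The fallback sets out from 10 and diol 5 and comes back at 14, closing the oxirane on a small fragment where aqueous base is harmless. Lithium methyl propiolate (methyl propiolate, LiN(SiMe3)2, THF, −78 °C) adds to 10 in the same Cornforth sense to give methyl (4S,5R)-5-chloro-4-hydroxyhex-2-ynoate F4. LiOH in THF/water at 0 °C closes the oxirane and saponifies the ester, and cautious cold acidification gives (4S,5S)-4,5-epoxyhex-2-ynoic acid F5, two equivalents of which are coupled at once with 5 (DIC, catalytic DMAP, CH2Cl2, −20 °C) to give 14.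

Step 10. DDQ may oxidise the free phenols of rings B and C in competition with PMB cleavage, and acyl groups may be lost from the quinone during isolation. The fallback sets out from 15 and comes back at 18, reversing the order of unmasking so that no free phenol meets the oxidant. DDQ in CH2Cl2/pH 7 buffer converts 15 into 2,5-bis[4-(tert-butyldimethylsilyloxy)phenyl]-3,6-dioxocyclohexa-1,4-diene-1,4-diyl bis[(2Z,4S,5S)-4,5-epoxyhex-2-enoate] F6, and Et3N·3HF in MeCN at 0 °C then removes the two silyl groups to give 18.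

**Further compounds**

F1 | step 6 | 2,5-bis[4-(tert-butyldimethylsilyloxy)phenyl]-3,6-bis[(4-methoxybenzyl)oxy]-1,4-phenylene bis[(diphenoxyphosphoryl)acetate] | O=C(CP(=O)(Oc1ccccc1)Oc1ccccc1)Oc1c(-c2ccc(O[Si](C)(C)C(C)(C)C)cc2)c(OCc2ccc(OC)cc2)c(OC(=O)CP(=O)(Oc2ccccc2)Oc2ccccc2)c(-c2ccc(O[Si](C)(C)C(C)(C)C)cc2)c1OCc1ccc(OC)cc1
F2 | step 6 | [(2S,3S)-3-methyloxiran-2-yl]methanol | C[C@@H]1O[C@H]1CO
F3 | step 6 | (2R,3S)-3-methyloxirane-2-carbaldehyde | C[C@@H]1O[C@H]1C=O
F4 | step 7 | methyl (4S,5R)-5-chloro-4-hydroxyhex-2-ynoate | C[C@@H](Cl)[C@@H](O)C#CC(=O)OC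
F5 | step 7 | (4S,5S)-4,5-epoxyhex-2-ynoic acid | C[C@@H]1O[C@H]1C#CC(=O)O
F6 | step 10 | 2,5-bis[4-(tert-butyldimethylsilyloxy)phenyl]-3,6-dioxocyclohexa-1,4-diene-1,4-diyl bis[(2Z,4S,5S)-4,5-epoxyhex-2-enoate] | C[C@@H]1O[C@H]1/C=C\C(=O)OC1=C(c2ccc(O[Si](C)(C)C(C)(C)C)cc2)C(=O)C(OC(=O)/C=C\[C@@H]2O[C@H]2C)=C(c2ccc(O[Si](C)(C)C(C)(C)C)cc2)C1=O
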